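**Retrosynthetic overview**
- (2S)-Naringenin 1 supplies every atom of the flavanone half and the only stereocentre (C2). It is 7-O-methylated to (2S)-sakuranetin 2, and its 4'-OH is then turned into the leaving group of aryl triflate 3.
- Luteolin 4 supplies the whole flavone half, including the ether oxygen (its O3').
- The one key disconnection of target 5 is the diaryl ether bond C4'(flavanone ring B)–O3'(flavone ring B), made last by light-driven nickel catalysis between 3 and unprotected 4.
- No ring is formed in the route: rings A, C and B of both halves are bought intact. Bond order: O–CH3, then O–S, then aryl C–O.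

Assumption: (2S)-naringenin (aglycone of the citrus glycoside naringin) is bought as the single enantiomer and its ee is confirmed by chiral HPLC before use.

Abbreviations: dtbbpy = 4,4'-di-tert-butyl-2,2'-bipyridine; ppy = 2-phenylpyridinate; dme = 1,2-dimethoxyethane; DMA = N,N-dimethylacetamide.

**Step 1**
Reactants: 1 (2S)-naringenin
Product: 2 (2S)-sakuranetin [(2S)-5-hydroxy-2-(4-hydroxyphenyl)-7-methoxychroman-4-one]
Conditions: MeI (1.1 equiv), KHCO3 (1.5 equiv), DMF, 35 °C, 16 h, N2
Reagents that add atoms: methyl iodide, CI
Why: Williamson-type SN2 O-methylation gated by acidity, since KHCO3 ionises only the 7-OH (a vinylogous acid, pKa about 7.5) and not the 4'-OH (pKa about 10) or the chelated 5-OH, and without a ring B phenoxide the C2 stereocentre is not opened.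

**Step 2**
Reactants: 2 (2S)-sakuranetin
Product: 3 4-[(2S)-5-hydroxy-7-methoxy-4-oxochroman-2-yl]phenyl trifluoromethanesulfonate
Conditions: Tf2O (1.1 equiv), pyridine (3 equiv), CH2Cl2, −20 to 0 °C, 1 h
Reagents that add atoms: triflic anhydride, O=S(=O)(OS(=O)(=O)C(F)(F)F)C(F)(F)F
Why: Phenol O-sulfonylation (triflation) of the only unchelated phenol, the 5-OH being tied up in its hydrogen bond to the C4 carbonyl, under cold, weakly basic conditions that leave C2 untouched.

**Step 3**
Reactants: 3 4-[(2S)-5-hydroxy-7-methoxy-4-oxochroman-2-yl]phenyl trifluoromethanesulfonate; 4 luteolin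
Product: 5 5,7-dihydroxy-2-[4-hydroxy-3-[4-[(2S)-5-hydroxy-7-methoxy-4-oxochroman-2-yl]phenoxy]phenyl]-4H-chromen-4-one (target)
Conditions: NiBr2(dme) (10 mol %), dtbbpy (10 mol %), [Ir(ppy)2(dtbbpy)]PF6 (1 mol %), K2CO3 (5 equiv), 4 (2 equiv), degassed DMA, 456 nm LEDs, 25 °C, 24 h; then 1 M HCl work-up
Reagents that add atoms: none
Why: Proposed new method: site-selective mono-O-arylation of an unprotected catechol polyphenol by potential-gated nickel/photoredox C–O cross-coupling, in which zerovalent nickel (formed by the reduced iridium photocatalyst) inserts into the C–OTf bond of 3, the resulting aryl complex of divalent nickel is chelated by the 3',4'-catecholate of 4 (its only dianionic chelating site), only this electron-rich chelate is oxidised by the mild excited photocatalyst (about +0.66 V against SCE, too weak for a simple nickel phenoxide such as the 7-O-bound one), and the trivalent-nickel/semiquinonate species so formed reductively eliminates the aryl group onto O3', the more electron-rich oxygen because O4' is delocalised into the chromone carbonyl, leaving a monophenol that can no longer chelate so that arylation stops at one; the closest known reaction type is nickel/photoredox C–O coupling of aryl bromides with alcohols or simple phenols, and the 25 °C carbonate conditions do not touch the C2 stereocentre, which is never a reacting atom.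

**Compound list**
1 | (2S)-naringenin, (2S)-5,7-dihydroxy-2-(4-hydroxyphenyl)chroman-4-one | Oc1cc(O)c2c(c1)O[C@H](c1ccc(O)cc1)CC2=O | starting material
2 | (2S)-sakuranetin, (2S)-5-hydroxy-2-(4-hydroxyphenyl)-7-methoxychroman-4-one | COc1cc(O)c2c(c1)O[C@H](c1ccc(O)cc1)CC2=O | intermediate
3 | 4-[(2S)-5-hydroxy-7-methoxy-4-oxochroman-2-yl]phenyl trifluoromethanesulfonate | COc1cc(O)c2c(c1)O[C@H](c1ccc(OS(=O)(=O)C(F)(F)F)cc1)CC2=O | intermediate
4 | luteolin, 2-(3,4-dihydroxyphenyl)-5,7-dihydroxy-4H-chromen-4-one | O=c1cc(-c2ccc(O)c(O)c2)oc2cc(O)cc(O)c12 | starting material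
5 | 5,7-dihydroxy-2-[4-hydroxy-3-[4-[(2S)-5-hydroxy-7-methoxy-4-oxochroman-2-yl]phenoxy]phenyl]-4H-chromen-4-one | COc1cc(O)c2c(c1)O[C@H](c1ccc(Oc3cc(-c4cc(=O)c5c(O)cc(O)cc5o4)ccc3O)cc1)CC2=O | target

**Totals**
Total step count: 3. Longest linear sequence: 3 steps (1 → 2 → 3 → 5); luteolin 4 enters in the last step.

**Steps most likely to fail, with fallbacks**

Step 3 (the proposed new coupling) is the most likely to fail. The risks are arylation at O7 or O4' of luteolin, triflyl transfer from 3 to a phenoxide, light absorption by the luteolin anions, binding of nickel at the 5-hydroxy-4-keto sites, and base-induced erosion of ee at C2. The regiochemistry would be checked by HMBC/NOE and the ee by chiral HPLC. The fallback uses known chemistry and sets out from 4 (with 3 as made in the route). Luteolin is benzylated at its two most acidic hydroxyls (BnBr 2.2 equiv, K2CO3, DMF, 25 °C) to give 4',7-di-O-benzylluteolin F5, which keeps only the 3'-OH and the chelated 5-OH free. F5 is joined to triflate 3 by thermal palladium-catalysed diaryl ether formation (Pd2(dba)3, tBuXPhos, K3PO4, toluene, 90 °C) to give the 4''',7''-di-O-benzyl ether of the target F6. Hydrogenolysis (H2 1 atm, palladium on carbon, EtOAc/MeOH, 25 °C) removes both benzyl groups and comes back to the route at 5.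

Step 1 may over-methylate to the 4',7-dimethyl ether or stall, and any 4'-phenoxide formed could erode the ee. The fallback replaces the acidity-gated alkylation by a protecting-group sequence that sets out from 1. Acetylation (Ac2O 2.2 equiv, pyridine, 0 °C) gives (2S)-naringenin 4',7-diacetate F1. The more activated 7-O-acetyl is removed selectively (PhSH, imidazole, N-methylpyrrolidone, 0 °C) to give (2S)-naringenin 4'-acetate F2. Neutral Mitsunobu methylation of the now unique acidic 7-OH (MeOH, PPh3, DIAD, THF, 0 to 25 °C) gives (2S)-sakuranetin 4'-acetate F3. Acidic methanolysis (1 M HCl in MeOH, 25 °C), under which flavanones do not racemise, comes back to the route at 2.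

Step 2 may give some 5-O-triflate or bis-triflate, or 3 may prove too prone to sulfur attack by phenoxides in step 3. The fallback sets out from 2 and changes the electrophile class. Sulfur–fluoride exchange with SO2F2 (generated ex situ, Et3N, CH2Cl2, 25 °C) gives 4-[(2S)-5-hydroxy-7-methoxy-4-oxochroman-2-yl]phenyl fluorosulfate F4. This bench-stable aryl fluorosulfate is used in place of 3 in the nickel/photoredox coupling with 4 under the step 3 conditions and comes back to the route at 5.

**Further compounds**
F1 | step 1 | (2S)-naringenin 4',7-diacetate | CC(=O)Oc1cc(O)c2c(c1)O[C@H](c1ccc(OC(C)=O)cc1)CC2=O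
F2 | step 1 | (2S)-naringenin 4'-acetate | Oc1cc(O)c2c(c1)O[C@H](c1ccc(OC(C)=O)cc1)CC2=O
F3 | step 1 | (2S)-sakuranetin 4'-acetate | COc1cc(O)c2c(c1)O[C@H](c1ccc(OC(C)=O)cc1)CC2=O
F4 | step 2 | 4-[(2S)-5-hydroxy-7-methoxy-4-oxochroman-2-yl]phenyl fluorosulfate | COc1cc(O)c2c(c1)O[C@H](c1ccc(OS(=O)(=O)F)cc1)CC2=O
F5 | step 3 | 4',7-di-O-benzylluteolin | O=c1cc(-c2ccc(OCc3ccccc3)c(O)c2)oc2cc(OCc3ccccc3)cc(O)c12
F6 | step 3 | 4''',7''-di-O-benzyl ether of the target (benzyl on the flavone 7-O and on the flavone ring B 4-O) | COc1cc(O)c2c(c1)O[C@H](c1ccc(Oc3cc(-c4cc(=O)c5c(O)cc(OCc6ccccc6)cc5o4)ccc3OCc7ccccc7)cc1)CC2=O
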